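Turn the question round: ask what Monday's flask would need in order to end above Saturday's.

| flask | starting complex | incoming ligand | remark | time |
|---|---|---|---|---|
| cedar | 0.061 M | 0.30 M | run made earlier |  |
| larch | 0.092 M | 0.30 M | run made earlier |  |
| ash | 0.19 M | 0.30 M | run made earlier |  |
| oak | 0.20 M | 0.17 M | run made earlier |  |
| Saturday's | 0.20 M | 0.300 M |  | 30 min |
| Monday's | 0.050 M | 0.0800 M |  | 15 min |

| run | time / min | complex with one exchanged / % |
|---|---|---|
| cedar | 1.33 | 9 |
| cedar | 2.50 | 11 |
| cedar | 4.00 | 15 |
| cedar | 8.00 | 25 |
| cedar | 15.0 | 31 |
| larch | 1.33 | 4 |
| larch | 2.50 | 8 |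
| larch | 4.00 | 15 |
| larch | 8.00 | 27 |
| larch | 15.0 | 31 |
| ash | 1.33 | 4 |
| ash | 2.50 | 13 |
| ash | 4.00 | 14 |
| ash | 8.00 | 25 |
| ash | 15.0 | 26 |
| oak | 1.33 | 3 |
| oak | 2.50 | 5 |
| oak | 4.00 | 13 |
| oak | 8.00 | 9 |
| oak | 15.0 | 24 |

(standard deviation of a reading: 2 percentage points)

- the numbers in the tables scatter with a standard deviation of 2 percentage points

* which of the two ends with the higher amount of complex with one exchanged, in percent of the starting complex charged ("neither" if they lie within 2 percentage points) (Saturday's / Monday's / neither)
* complex with one exchanged at the end, in percent of the starting complex charged, Saturday's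
* complex with one exchanged at the end, in percent of the starting complex charged, Monday's

Read the early rise first. At 4.00 min, cedar, larch and ash stand at 15%, 15% and 14%, although their starting complex runs from 0.061 M to 0.19 M, so take the rate as first order in starting complex, and assume first order in incoming ligand. Hold c(incoming ligand) at its charge, the pseudo-first-order view: Monday's flask has 0.0800 M of it against 0.050 M of starting complex, no large excess, so test the hold on the share reacted below. Then integrate:

−dc(starting complex)/dt = k·c(starting complex)·c(incoming ligand)

share reacted = 1 − exp(−E), with E = k·c(incoming ligand)·t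

Call E the ligand exposure. The mean of those three readings gives, with their scatter:

k = 0.132 /M/min

E(Monday's) = 0.159, share = 14.7%

That share of 0.050 M would use 9.19% of the incoming ligand charged to Monday's flask, so keep the hold.

Now take ash, the run nearest Saturday's flask: it reads 25% at 8.00 min and 26% at 15.0 min, a gap of 1 point beside a scatter of 2 points per reading, which shows neither a rise nor a plateau. To pass the later reading, Monday's flask needs an exposure of 0.301, twice what it has. So my reckoning puts Saturday's higher, near 26%.

The forecast also says Saturday's, but with 34% against 14%, holding that the intermediate “reacts on to a doubly exchanged complex at a similar rate”.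

Saturday's flask ends at 26.4% and Monday's at 14.2%, so the forecast's Saturday figure stands 7.6 points too high.

    starting complex + complex with one exchanged → side product (k = 0.0454 /M/min)
    complex with one exchanged + incoming ligand ⇌ leaving ligand + complex with two exchanged (K = 3.90, k = 0.113 /M/min)
    complex with two exchanged + incoming ligand ⇌ leaving ligand + complex with three exchanged (K = 0.320, k = 0.0679 /M/min)
    starting complex + incoming ligand ⇌ leaving ligand + complex with one exchanged (K = 0.630, k = 0.157 /M/min)
    starting complex ⇌ dormant form (K = 0.710, k = 0.00751 /min)

Monday's exposure of 0.159 gave 14.7%. With 0.020 M of incoming ligand, the neighbour has an exposure of 0.0397, which gives 3.89%, and that flask stands at 3.99%. In Monday's flask at 15.0 min, the forward rate of the first exchange uses incoming ligand 7.4 times as fast as that of the second. Complex with one exchanged stands there at 14.2% and complex with two exchanged at 0.957%.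

The data are calculated with constants of no real substance, noise included.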